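4 questions stand on this flask, and before asking how fast it runs I want one number that says whether its charge can carry it to the end.

the same everywhere: solid reagent 1.47 M
- blue: substrate 0.49 M; the very flask that is asked about, followed so far
- green: substrate 0.73 M; run made earlier
- flask: substrate 0.49 M; time 5.0 d

- blue (time / h: double product / %): 10.0: 0; 20.0: 3.3; 30.0: 6.1; 40.0: 11.8; 50.0: 17.0
- green (time / h: double product / %): 10.0: 0; 20.0: 2.6; 30.0: 5.7; 40.0: 8.7; 50.0: 13.3

(standard deviation of a reading: 1 percentage point)

- solid reagent is a solid; its amount is given per volume of the solution
- the numbers in the tables scatter by 1 percentage point (one standard deviation)
- at the start none of the solid reagent is in solution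
- coupling partner is what solid reagent becomes in solution

- alder: doubling the dissolution coefficient of the solid reagent, all else as stated
- ash: doubling the solubility of the solid reagent, all else as stated

- double product at 5.0 d, in percent of the substrate charged
- concentration of coupling partner in solution at 12 h, in percent of saturation
- the change that raises the amount of double product at 5.0 d, in percent of the substrate charged most ("none" if none brings more than 2 percentage points) (alder / ash / none)
- amount of double product at 5.0 d, in percent of the substrate charged, after ash

I read double product as two couplings on each substrate, each taking one coupling partner from the solid reagent. So I take c_S, the solid reagent charged, and c_A, the substrate charged: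

K = c_S / (2 c_A) = 1.50

K is the cover: solid reagent charged per partner that full doubling needs. On that reading the highest double product a charge allows is K, or 100% where K exceeds 1. Here K lies above 1, so the charge sets no ceiling below full conversion, and y, the double product at the asked time, is a question of pace.

Two extreme versions should bracket y, both run on from the last blue reading:

pace since the second blue reading kept: 49.0%

growth with the square of time kept: 97.9%

The square belongs to two couplings in sequence at a steady level of coupling partner while substrate stays near its charge, and substrate cannot stay there while this much product forms, so I expect this version to run high. The straight line ignores a gain per reading that rises from 2.8 percentage points to 5.2 points, though scatter blurs that rise, so I expect it to run low. I commit to the middle, 73.4%.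

The forecast gives 58%, 55%, ash and 85%, saying: “The solid (3 equivalents) suffices, so ash wins.”

The flask gives y = 64.4%, inside my bracket and 9.0 points under its middle. It also gives 49.5% of saturation at 12 h; ash is best, adding 32 points against 14 points for alder, and reaches 96.8%.

    substrate + coupling partner → first product (k = 0.240 M⁻¹ h⁻¹)
    coupling partner + first product → double product (k = 0.310 M⁻¹ h⁻¹)
    solid reagent ⇌ coupling partner, rate k3*(cs3 - [coupling partner]) while solid is left; crystals form when [coupling partner] > cs3 (solubility = 0.120 M, k = 0.130 h⁻¹)

In this flask at 2.50 d first product stood at 32.2%, ahead of double product at 25.3%. At 5.00 d double product led with 64.4% against 21.3% of first product, while solid reagent, at cover 1.50, still held 44.2% of its own charge.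

The neighbour charged with 0.59 M of solid reagent has K = 0.602, below 1, which makes solid reagent the limiting reagent and caps double product at 60.2%. That neighbour gives 45.5% at 5.00 d, with 28.8% as first product, 26% of substrate left and solid reagent at 0%.

All runs come from a simulation from invented constants.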